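Its constants are assumed; the rest is arithmetic.

I began with the easy step: gas passes into the solution, where rival reagent starts from nothing.

    starting material + partner → target (k1 = 370 /M/s)
    starting material + rival reagent → side product (k2 = 250 /M/s)
    gas ⇌ rival reagent, rate k3*(csat - [rival reagent]) (k3 = 0.26 /s, csat = 0.30 mM)
    rival reagent + target ⇌ idle adduct, settled at all times (K4 = 16000 /M)

- alpha: starting material 5.0 × 10⁻⁴ M; partner 1.00 equiv; gas 0.30 mM (held); time 4.0 s
- epsilon: starting material 5.0 × 10⁻⁴ M; partner 1.30 equiv; gas 0.30 mM (held); time 4.0 s

- for target the idle adduct is counted in
- at the start none of rival reagent is dissolved
- run time (alpha): 4.0 s

- which of these there is most of at the end, counted by the starting material in it, alpha (target / side product / starting material)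
- which of these there is most of at the end, counted by the starting material in it, epsilon (target / side product / starting material)
- how much there is at the end of the one of these that leads, in percent of the starting material charged: alpha
- how much there is at the end of the one of these that leads, in percent of the starting material charged: epsilon

This was my note for the person taking over the bench. The flask held starting material and partner, with rival reagent dissolving in. Leaving its reactions out, I reckoned rival reagent at 0.194 mM at 4.0 s, and its two reactions could pull it lower.

I followed one molecule of starting material to its fork. I kept 3.82 as the fork odds, the coupling constant times [partner] over the side constant times [rival reagent], a momentary selectivity factor. That figure took alpha's partner at its charge and rival reagent at that ceiling. So I expected the path to target to stay faster than the path to side product, and I reckoned the coupling by itself, as second order.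

For alpha that gave 42.5% target and 57.5% starting material, before any loss to side product. For epsilon it gave 51.9% target, in the lead. I asked that the partner be left alone: alpha and epsilon differ in it, and the path to target runs on it.

The forecast gave starting material at 54% for alpha, below my figure, and target at 51% for epsilon, with a rival reagent that “dissolves slowly”.

In the simulation, alpha ended with starting material in the lead at 54.1%. Epsilon ended with target in the lead at 51.2%. At the end of epsilon, starting material had a half-life of 4.8 s on the path to target, shorter than 31 s on the path to side product. That second half-life is long against the run of 4.0 s, and side product stood at 3.20%. The ratio of the two half-lives gives fork odds of 6.46 at the end of epsilon, while the end of alpha gives 4.27. The neighbour of epsilon with 2.20 equiv of partner ends at odds of 15.5, with side product at 1.77%.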